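| setting | grey | teal | green | winter | dawn | spring | midnight |
|---|---|---|---|---|---|---|---|
| starting material | 0.050 M | 0.050 M | 0.050 M | 0.050 M | 0.050 M (fed, over 50.0 min) | 0.050 M | 0.050 M |
| protic impurity | 2.5 mM | 3.5 mM | 5.5 mM | 2.50 mM | 2.50 mM | 2.50 mM | 2.50 mM |
| remark | run made earlier | run made earlier | run made earlier | a closed flask charged with all of it at once and left for 50 min | all but starting material at the start; starting material goes in evenly over 50.0 min, the run ends at 50 min | one stirred flow tank at steady state, fed with the mixture as stated, mean residence time 50 min | a tube with plug flow, the mixed feed as stated, residence time 50 min |
| time |  |  |  | 50 min | 50 min |  | 50 min |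

| run | time / min | target / % | over-reaction product / % |
|---|---|---|---|
| grey | 4.00 | 3 | 3 |
| grey | 6.00 | 8 | 0 |
| grey | 10.0 | 5 | 0 |
| grey | 15.0 | 11 | 0 |
| grey | 20.0 | 17 | 2 |
| grey | 30.0 | 32 | 4 |
| grey | 50.0 | 61 | 18 |
| teal | 3.00 | 1 | 0 |
| teal | 10.0 | 3 | 0 |
| teal | 15.0 | 9 | 0 |
| teal | 25.0 | 24 | 3 |
| teal | 40.0 | 48 | 6 |
| teal | 50.0 | 57 | 13 |
| teal | 60.0 | 57 | 20 |
| green | 3.00 | 2 | 1 |
| green | 10.0 | 8 | 2 |
| green | 15.0 | 10 | 0 |
| green | 25.0 | 21 | 4 |
| green | 40.0 | 41 | 11 |
| green | 50.0 | 55 | 15 |
| green | 60.0 | 58 | 23 |

(scatter of a reading: 1.5 percentage points)

- the stated concentrations are those of everything mixed, before any reaction; amounts are the same in each set-up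
- the analysis behind the earlier runs scatters by 1.5 percentage points, standard deviation
- the feed brings no volume worth counting
- the earlier runs were made in a closed, stirred flask

- the set-up with the highest share of target in all that became target or over-reaction product, at the outlet or at the end ("none" if the first two lie within 2 percentage points) (winter / dawn / spring / midnight / none)
- share of target in all that became target or over-reaction product, at the outlet or at the end, winter
- share of target in all that became target or over-reaction product, at the outlet or at the end, dawn
- share of target in all that became target or over-reaction product, at the outlet or at the end, spring
- share of target in all that became target or over-reaction product, at the outlet or at the end, midnight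

If over-reaction product forms from target by a steady first-order step, its amount is that rate constant times the area under the target curve. The share of target, the selectivity asked for, is then one over one plus that rate constant times the holding time, meaning the area divided by the final target. In the teal and green runs, the gain in over-reaction product from 40.0 min to 60.0 min, divided by the target area there, reads 0.0121 /min, the ageing rate of target.

Two extremes bracket the share at 50 min. Target born entirely at the first moment keeps 54.6 %, and target born at the last moment keeps 100 %. We place the real set-ups between them. The grey area gives winter, and midnight with it, a holding time of 22.0 min, so a share of 78.9 %. In spring, the tank balance makes the holding time the residence time, so the share is 62.2 %. In dawn, if target grows as the square of time under the even feed, the holding time is a third of the run and the share is 83.2 %, so we choose dawn, higher than either.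

The forecast chose dawn, with 78 % for winter, 88 % for dawn, 62 % for spring and 78 % for midnight, holding for dawn that “the target is young”. Its dawn value stands higher than our 83.2 %.

The simulation gives dawn: 78.3 % for winter, 87.2 % for dawn, 62.5 % for spring and 78.3 % for midnight.

    starting material → target (k = 6.90 × 10⁻⁵ /s)
    starting material + protic impurity → quenched substrate (k = 0.0640 /M/s)
    starting material + target → 2 target (k = 0.0330 /M/s)
    target → over-reaction product (k = 2.00 × 10⁻⁴ /s)

The dawn share corresponds to a holding time of 12.1 min, shorter than a third of the run. At 43.1 min in dawn, the step of starting material with target uses starting material 3.0 times as fast as the plain passing of starting material into target, and half of that step's turnover up to the end of the run is done by 43.1 min. For the dawn flask charged with 0.013 M of starting material, the same third-of-the-run holding time, with the same ageing rate of target, gives 83.2 %. The computed share there is 83.5 %.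

The numbers in the tables come from a simulation on assumed constants, noise included.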